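- I begin with an easy division. Monomer in chains and initiator are both given on the free monomer charged, so the last percentage of monomer in chains over the mol% of initiator counts monomer units per initiator.

| flask | free monomer | transfer agent | initiator | remark | time |
|---|---|---|---|---|---|
| elm | 0.40 M | 0.040 M | 0.67 mol% | run made earlier |  |
| oak | 0.40 M | 0.040 M | 1.5 mol% | run made earlier |  |
| cedar | 0.80 M | 0.040 M | 1 mol% | run made earlier |  |
| north | 0.40 M | 0.0400 M | 1 mol% |  | 6.0 h |
| north-east | 0.40 M | 0.0400 M | 1 mol% |  | 25 h |

| run | time / h | monomer in chains / % | free monomer / % |
|---|---|---|---|
| elm | 0.500 | 2.3 | 98.0 |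
| elm | 1.33 | 3.7 | 96.3 |
| elm | 3.00 | 4.3 | 96.1 |
| elm | 8.00 | 4.9 | 95.0 |
| oak | 0.500 | 5.0 | 95.2 |
| oak | 1.33 | 9.6 | 90.3 |
| oak | 3.00 | 11.0 | 90.2 |
| oak | 8.00 | 10.0 | 90.2 |
| cedar | 0.833 | 11.3 | 88.8 |
| cedar | 2.50 | 13.6 | 86.8 |
| cedar | 5.00 | 14.1 | 85.8 |
| cedar | 8.00 | 13.3 | 85.7 |

(readings scatter by 0.5 percentage points)

- the average divides the monomer in chains by the number of chains begun, living and dead together
- the earlier runs do not show the number of chains; that part of a forecast is a guess

- which of the two ends with the longer chains by the average number of monomer units in a chain (chains begun, living or dead) ("neither" if they lie within 10%) (north / north-east / neither)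
- average number of monomer units in a chain (chains begun, living or dead) at the end, north
- average number of monomer units in a chain (chains begun, living or dead) at the end, north-east

- My first way uses the two runs at the monomer charge of north. Elm gives 7.31 and oak 6.67, although oak carries about twice the initiator, and a scatter of 0.5 percentage points on elm's 4.9% covers the gap.
- Their mean, 6.99, is what I carry: monomer in chains at the end divided by initiator charged, the units per initiator.
- My second way uses a different run. Cedar gives 13.3 at 0.80 M of free monomer, and if the figure follows the monomer charge, at fixed transfer agent, that becomes 6.65 at 0.40 M. The two ways agree within the scatter, so I trust the figure and its proportion to monomer.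
- The readings can't count chains. I assume that a chain takes one initiator to begin and that some initiator may begin none, which makes 6.99, a figure read from scattered readings, a rough floor for the length.
- Oak's free monomer reads 90.2% at 3.00 h and 90.2% at 8.00 h. Since 6.0 h is later than that first flat reading, I expect equal lengths in north and north-east, a little above 6.99.
- The forecast is neither, with 4 units in north and 4 in north-east, on its view that “the initiator seems to be spent early”; we agree on the time, but its length is less than mine.

    free monomer + initiator → living end + monomer in chains (k = 7.60 L mol⁻¹ h⁻¹)
    free monomer + living end → monomer in chains + living end, rate k2*[living end]*[free monomer] (k = 47.0 L mol⁻¹ h⁻¹)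
    living end + transfer agent → dead chain (kL = 72.0 L mol⁻¹ h⁻¹)
    initiator → spent initiator (k = 0.300 h⁻¹)

- The flask gives 7.59 in north and 7.59 in north-east, so the answer is neither, and the length stands above my floor, with 0.00363 M of dead chain from 0.00400 M of initiator charged in north at 6.00 h. In north the initiator is at 0% of its charge at 6.00 h while 93% of the free monomer remains, and in north-east at 0.557 h growth uses free monomer 12 times as fast as the beginning of chains does. Carried to a flask like north-east but with 1.6 M of free monomer, 6.99 becomes 28.0, and that flask ends at 29.0.

All runs are calculated for an exercise; noise was put on by code.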